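**Plan**

- The retrosynthesis first cuts the acyl C–O bond of the ferulate ester. In the remaining (2R)-2-(hydroxymethyl)-2-methyl-2H-chromene, C3=C4 is rehydrated at C3 and the CH2OH is raised to a methyl ester.
- The enabling feature is C2 of the pyran ring: a quaternary carbon bonded to O1, C3, CH3 and a carboxyl-level carbon. It corresponds to the carbene carbon of methyl 2-diazopropanoate, so O1–C2 and C2–C3 are cut together. This leaves a phenol whose ortho carbon carries CH2–CHO (future C4 and C3).
- Forward, the arene is bought as acetovanillone and the side chain is installed by O-allylation, Claisen rearrangement and ozonolysis. The pyran ring, the only ring made, closes in one step, and the ferulate chain is joined last.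
- The single stereocentre (C2, R) is set in the ring-forming step by a chiral phosphoric acid. The C3 carbinol formed with it is removed by dehydration toward C4, and C2 has no hydrogen, so it cannot epimerise later.

Key step: step 5

Assumption: the sense of induction of the phosphoric acid in step 5 cannot be predicted with confidence; the enantiomer of TRIP that favours the 2R series is used. The C3 configuration shown is nominal, since C3 becomes planar in step 7.

**Route**

Step 1
Reactants: 1 acetovanillone, 1-(4-hydroxy-3-methoxyphenyl)ethanone; 2 allyl bromide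
Product: 3 1-[3-methoxy-4-(prop-2-enyloxy)phenyl]ethanone
Conditions: K2CO3, acetone, reflux
Reagents that add atoms: none
Why: Williamson ether synthesis, in which the phenoxide (made more acidic by the para-acetyl group) is O-alkylated by the primary allylic bromide while the ketone is inert to carbonate.

Step 2
Reactants: 3 1-[3-methoxy-4-(prop-2-enyloxy)phenyl]ethanone
Product: 4 1-[4-hydroxy-3-methoxy-5-(prop-2-enyl)phenyl]ethanone
Conditions: N,N-diethylaniline, 195 °C, argon
Reagents that add atoms: none
Why: Aromatic Claisen rearrangement, in which the [3,3] shift can deliver the allyl group only to the one free ortho carbon and tautomerisation restores the phenol.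

Step 3
Reactants: 4 1-[4-hydroxy-3-methoxy-5-(prop-2-enyl)phenyl]ethanone
Product: 7 1-(2-hydroxy-7-methoxy-2,3-dihydro-1-benzofuran-5-yl)ethanone (racemic lactol), via secondary ozonide 5 (not isolated), via open hydroxy aldehyde 6 (not isolated)
Conditions: O3, CH2Cl2, −78 °C, stopped when the alkene is consumed; then PPh3, −78 °C to rt
Reagents that add atoms: ozone, O=[O+][O-]
Why: Ozonolysis with reductive work-up, in which the terminal alkene reacts much faster than the acetyl-deactivated phenol ring and the released aldehyde is held reversibly by the ortho hydroxyl as the five-membered lactol.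

Step 4
Reactants: 8 methyl 2-methyl-3-oxobutanoate (methyl 2-methylacetoacetate)
Product: 9 methyl 2-diazopropanoate
Conditions: 4-acetamidobenzenesulfonyl azide, DBU, MeCN, 0 °C to rt; kept as a titrated CH2Cl2 solution
Reagents that add atoms: 4-acetamidobenzenesulfonyl azide, CC(=O)Nc1ccc(cc1)S(=O)(=O)N=[N+]=[N-]
Why: Deacylative (Regitz) diazo transfer, in which the enolate of the 2-alkyl β-keto ester adds to the sulfonyl azide and the adduct fragments with transfer of the acetyl group to the sulfonamide nitrogen.

Step 5
Reactants: 7 1-(2-hydroxy-7-methoxy-2,3-dihydro-1-benzofuran-5-yl)ethanone, which enters through its open tautomer 6, 2-(5-acetyl-2-hydroxy-3-methoxyphenyl)acetaldehyde; 9 methyl 2-diazopropanoate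
Product: 11 methyl (2R,3S)-6-acetyl-3-hydroxy-8-methoxy-2-methylchromane-2-carboxylate, via ester enol 10 (not isolated)
Conditions: Rh2(OPiv)4 (2 mol %), the appropriate enantiomer of TRIP [3,3′-bis(2,4,6-triisopropylphenyl)-1,1′-binaphthyl-2,2′-diyl hydrogen phosphate] (10 mol %), 4 Å MS, CH2Cl2, −30 °C, 9 added over 2 h by syringe pump
Reagents that add atoms: none
Why: Proposed new method: loss of N2 from 9 at dirhodium gives an electrophilic methyl(methoxycarbonyl)carbene that is captured by the phenolic oxygen of open-chain 6 (released from lactol 7 by acid-catalysed ring–chain tautomerism), and the resulting oxonium ylide, as its enol 10, adds through carbon to the aldehyde two atoms from the ring before the 1,2-proton shift can give the plain O–H insertion product, so that O1–C2 and C2–C3 form in one operation. The closest known reaction types are the dirhodium carboxylate/chiral phosphoric acid co-catalysed aldol-type trapping of oxonium ylides derived from aryldiazoacetates and the asymmetric O–H insertion of 2-diazopropanoates into phenols; an alkyl diazoester, a phenol and a tethered aldehyde have not been joined in this way. The pyran ring closes by a 6-(enolexo)-exo-trig aldol addition. C2 is controlled by the phosphoric acid, which hydrogen-bonds the enol hydroxyl and the aldehyde oxygen in a bridged, chair-like transition state and so exposes one enol face; C3 follows from that chair and is written with the hydroxyl cis to the ester, its epimer being equally usable. The step needs the aldol closure to outrun proton transfer and β-hydride migration of the carbene to methyl acrylate, which the intramolecular acid-activated aldehyde, the bulky pivalate ligands, the low temperature and the slow addition of 9 are meant to secure, and it needs the phenol rather than the lactol hydroxyl to take the carbene, which the para-acetyl group and the hydrogen bond from the phenol to the neighbouring methoxy group should favour by raising the share of open-chain 6.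

Step 6
Reactants: 11 methyl (2R,3S)-6-acetyl-3-hydroxy-8-methoxy-2-methylchromane-2-carboxylate
Product: 12 methyl (2R,3S)-6-acetyl-8-methoxy-2-methyl-3-(methylsulfonyloxy)chromane-2-carboxylate
Conditions: MsCl, Et3N, CH2Cl2, 0 °C
Reagents that add atoms: methanesulfonyl chloride, CS(=O)(=O)Cl
Why: Sulfonylation of the secondary alcohol through sulfene, in which the hydroxyl is never converted to a free alkoxide, so retro-aldol opening of the β-hydroxy ester is not expected and no stereocentre is touched.

Step 7
Reactants: 12 methyl (2R,3S)-6-acetyl-8-methoxy-2-methyl-3-(methylsulfonyloxy)chromane-2-carboxylate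
Product: 13 methyl (2R)-6-acetyl-8-methoxy-2-methyl-2H-chromene-2-carboxylate
Conditions: DBU, toluene, 80 °C, light excluded
Reagents that add atoms: none
Why: E2 elimination, in which only the benzylic C4 hydrogens are available because C2 is quaternary, giving the arene-conjugated 2H-chromene while C2 keeps its configuration.

Step 8
Reactants: 13 methyl (2R)-6-acetyl-8-methoxy-2-methyl-2H-chromene-2-carboxylate
Product: 14 1-[(2R)-2-(hydroxymethyl)-8-methoxy-2-methyl-2H-chromen-6-yl]ethanol (both epimers at the side-chain carbinol)
Conditions: LiAlH4, THF, 0 °C; Fieser work-up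
Reagents that add atoms: none
Why: Hydride reduction of ester and ketone by LiAlH4, which leaves the styrene-type alkene and aryl ethers alone and does not involve C2; the unselectively formed carbinol centre is removed in step 9.

Step 9
Reactants: 14 1-[(2R)-2-(hydroxymethyl)-8-methoxy-2-methyl-2H-chromen-6-yl]ethanol
Product: 15 1-[(2R)-2-(hydroxymethyl)-8-methoxy-2-methyl-2H-chromen-6-yl]ethanone
Conditions: activated MnO2, CH2Cl2, rt, light excluded
Reagents that add atoms: none
Why: MnO2 oxidation selective for the electron-rich benzylic secondary alcohol (para to the ring oxygen), while the primary homoallylic alcohol is not activated and survives.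

Step 10
Reactants: 16 ferulic acid, (E)-3-(4-hydroxy-3-methoxyphenyl)prop-2-enoic acid
Product: 18 (E)-3-[4-(tert-butyldimethylsilyloxy)-3-methoxyphenyl]prop-2-enoic acid, via bis-silyl ferulate 17 (not isolated)
Conditions: TBSCl (2.5 equiv), imidazole, DMF, rt; then AcOH, THF, H2O, rt
Reagents that add atoms: tert-butyldimethylsilyl chloride, CC(C)(C)[Si](C)(C)Cl
Why: Silylation of phenol and acid followed by selective hydrolysis of the much more labile silyl ester, the aryl silyl ether being stable to mild aqueous acid.

Step 11
Reactants: 15 1-[(2R)-2-(hydroxymethyl)-8-methoxy-2-methyl-2H-chromen-6-yl]ethanone; 18 (E)-3-[4-(tert-butyldimethylsilyloxy)-3-methoxyphenyl]prop-2-enoic acid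
Product: 19 [(2R)-6-acetyl-8-methoxy-2-methyl-2H-chromen-2-yl]methyl (E)-3-[4-(tert-butyldimethylsilyloxy)-3-methoxyphenyl]prop-2-enoate
Conditions: EDC·HCl, DMAP, CH2Cl2, rt, light excluded
Reagents that add atoms: none
Why: Steglich esterification, in which DMAP transfers the acyl group to the primary, β-branched alcohol while the silyl ether prevents self-acylation of the phenol and the E alkene is untouched.

Step 12
Reactants: 19 [(2R)-6-acetyl-8-methoxy-2-methyl-2H-chromen-2-yl]methyl (E)-3-[4-(tert-butyldimethylsilyloxy)-3-methoxyphenyl]prop-2-enoate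
Product: 20 [(2R)-6-acetyl-8-methoxy-2-methyl-2H-chromen-2-yl]methyl (E)-3-(4-hydroxy-3-methoxyphenyl)prop-2-enoate (CNP0168033.1)
Conditions: TBAF, AcOH, THF, 0 °C
Reagents that add atoms: none
Why: Fluoride-induced cleavage of the aryl silyl ether, buffered with acetic acid so that the cinnamate ester, the ketone and the chromene are not exposed to base.

**Compound list**

1 | acetovanillone, 1-(4-hydroxy-3-methoxyphenyl)ethanone | CC(=O)c1ccc(O)c(OC)c1 | starting material
2 | allyl bromide | C=CCBr | starting material
3 | 1-[3-methoxy-4-(prop-2-enyloxy)phenyl]ethanone | CC(=O)c1ccc(OCC=C)c(OC)c1 | intermediate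
4 | 1-[4-hydroxy-3-methoxy-5-(prop-2-enyl)phenyl]ethanone | CC(=O)c1cc(OC)c(O)c(CC=C)c1 | intermediate
5 | 1-[4-hydroxy-3-methoxy-5-(1,2,4-trioxolan-3-ylmethyl)phenyl]ethanone (secondary ozonide) | CC(=O)c1cc(OC)c(O)c(CC2OCOO2)c1 | intermediate
6 | 2-(5-acetyl-2-hydroxy-3-methoxyphenyl)acetaldehyde (open tautomer of 7) | CC(=O)c1cc(OC)c(O)c(CC=O)c1 | intermediate
7 | 1-(2-hydroxy-7-methoxy-2,3-dihydro-1-benzofuran-5-yl)ethanone (racemic lactol) | CC(=O)c1cc2CC(O)Oc2c(OC)c1 | intermediate
8 | methyl 2-methyl-3-oxobutanoate | CC(=O)C(C)C(=O)OC | starting material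
9 | methyl 2-diazopropanoate | COC(=O)C(C)=[N+]=[N-] | intermediate
10 | 2-[4-acetyl-2-methoxy-6-(2-oxoethyl)phenoxy]-1-methoxyprop-1-en-1-ol (ester enol) | COC(O)=C(C)Oc1c(CC=O)cc(C(C)=O)cc1OC | intermediate
11 | methyl (2R,3S)-6-acetyl-3-hydroxy-8-methoxy-2-methylchromane-2-carboxylate | COC(=O)[C@@]1(C)[C@@H](O)Cc2cc(C(C)=O)cc(OC)c2O1 | intermediate
12 | methyl (2R,3S)-6-acetyl-8-methoxy-2-methyl-3-(methylsulfonyloxy)chromane-2-carboxylate | COC(=O)[C@@]1(C)[C@@H](OS(C)(=O)=O)Cc2cc(C(C)=O)cc(OC)c2O1 | intermediate
13 | methyl (2R)-6-acetyl-8-methoxy-2-methyl-2H-chromene-2-carboxylate | COC(=O)[C@@]1(C)C=Cc2cc(C(C)=O)cc(OC)c2O1 | intermediate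
14 | 1-[(2R)-2-(hydroxymethyl)-8-methoxy-2-methyl-2H-chromen-6-yl]ethanol (carbinol epimers) | OC[C@@]1(C)C=Cc2cc(C(C)O)cc(OC)c2O1 | intermediate
15 | 1-[(2R)-2-(hydroxymethyl)-8-methoxy-2-methyl-2H-chromen-6-yl]ethanone | OC[C@@]1(C)C=Cc2cc(C(C)=O)cc(OC)c2O1 | intermediate
16 | ferulic acid | COc1cc(/C=C/C(=O)O)ccc1O | starting material
17 | tert-butyldimethylsilyl (E)-3-[4-(tert-butyldimethylsilyloxy)-3-methoxyphenyl]prop-2-enoate | COc1cc(/C=C/C(=O)O[Si](C)(C)C(C)(C)C)ccc1O[Si](C)(C)C(C)(C)C | intermediate
18 | (E)-3-[4-(tert-butyldimethylsilyloxy)-3-methoxyphenyl]prop-2-enoic acid | COc1cc(/C=C/C(=O)O)ccc1O[Si](C)(C)C(C)(C)C | intermediate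
19 | [(2R)-6-acetyl-8-methoxy-2-methyl-2H-chromen-2-yl]methyl (E)-3-[4-(tert-butyldimethylsilyloxy)-3-methoxyphenyl]prop-2-enoate | COc1cc(/C=C/C(=O)OC[C@@]2(C)C=Cc3cc(C(C)=O)cc(OC)c3O2)ccc1O[Si](C)(C)C(C)(C)C | intermediate
20 | [(2R)-6-acetyl-8-methoxy-2-methyl-2H-chromen-2-yl]methyl (E)-3-(4-hydroxy-3-methoxyphenyl)prop-2-enoate | COc1cc(/C=C/C(=O)OC[C@@]2(C)C=Cc3cc(C(C)=O)cc(OC)c3O2)ccc1O | target

**Step count**

Total: 12 steps. Longest linear sequence: 10 steps (1, 2, 3, 5, 6, 7, 8, 9, 11, 12).

**Steps most likely to fail**

Step 5 (new method). The carbene may be lost to β-hydride migration or to insertion into the lactol hydroxyl. Proton transfer may outrun the aldol closure, or the enol faces may be poorly differentiated.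

The fallback uses known reaction types, sets out from 4 and rejoins the route at 15. The allyl group of 4 would be isomerised with RuClH(CO)(PPh3)3 in toluene at 80 °C to 1-[4-hydroxy-3-methoxy-5-[(E)-prop-1-enyl]phenyl]ethanone F1. This phenol would be used in a palladium-catalysed asymmetric allylic etherification of 2-methyl-2-vinyloxirane, with the zerovalent palladium source Pd2(dba)3·CHCl3 and the DACH-phenyl Trost ligand, the ligand antipode being chosen to give the R ether. Attack at the tertiary allyl terminus should give 1-[4-{[(2R)-1-hydroxy-2-methylbut-3-en-2-yl]oxy}-3-methoxy-5-[(E)-prop-1-enyl]phenyl]ethanone F2. Ring-closing metathesis of F2 with the second-generation Grubbs catalyst, RuCl2(=CHPh)(PCy3)(H2IMes), in CH2Cl2 at 40 °C would expel propene and close the chromene, giving 15 directly with the ketone intact.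

Step 7. Anti-elimination at a mesylate flanked by a quaternary carbon may be slow. The heat then needed could erode the C2 configuration through reversible electrocyclic ring opening of the chromene, or let the amidine attack the ester or ketone.

The fallback sets out from 11 and rejoins at 13. Dess–Martin oxidation would give methyl (2R)-6-acetyl-8-methoxy-2-methyl-3-oxochromane-2-carboxylate F3. Deprotonation at the much more acidic C4 position with KN(SiMe3)2 at −78 °C and trapping with PhNTf2 would give methyl (2R)-6-acetyl-8-methoxy-2-methyl-3-(trifluoromethylsulfonyloxy)-2H-chromene-2-carboxylate F4. Palladium-catalysed formate reduction of the enol triflate (Pd(OAc)2, PPh3, Bu3N, HCO2H, DMF, 60 °C) would then deliver 13 without any elimination step.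

Step 3. Ozone may attack the electron-rich phenol ring, and the lactol–aldehyde pair may condense with itself during isolation.

The fallback sets out from 4 and rejoins at 7. Acetylation (Ac2O, pyridine) would give 4-acetyl-2-methoxy-6-(prop-2-enyl)phenyl acetate F5. Lemieux–Johnson cleavage (OsO4 cat., NaIO4, 2,6-lutidine, dioxane–water) would give 4-acetyl-2-methoxy-6-(2-oxoethyl)phenyl acetate F6; with the phenol masked, periodate cannot oxidise a free 2-methoxyphenol. Mild methanolysis (K2CO3, MeOH, 0 °C) would release the phenol, which closes to lactol 7.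

Further compounds
F1 | step 5 | 1-[4-hydroxy-3-methoxy-5-[(E)-prop-1-enyl]phenyl]ethanone | CC(=O)c1cc(OC)c(O)c(/C=C/C)c1
F2 | step 5 | 1-[4-{[(2R)-1-hydroxy-2-methylbut-3-en-2-yl]oxy}-3-methoxy-5-[(E)-prop-1-enyl]phenyl]ethanone | OC[C@@](C)(C=C)Oc1c(OC)cc(C(C)=O)cc1/C=C/C
F3 | step 7 | methyl (2R)-6-acetyl-8-methoxy-2-methyl-3-oxochromane-2-carboxylate | COC(=O)[C@@]1(C)C(=O)Cc2cc(C(C)=O)cc(OC)c2O1
F4 | step 7 | methyl (2R)-6-acetyl-8-methoxy-2-methyl-3-(trifluoromethylsulfonyloxy)-2H-chromene-2-carboxylate | COC(=O)[C@@]1(C)C(OS(=O)(=O)C(F)(F)F)=Cc2cc(C(C)=O)cc(OC)c2O1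
F5 | step 3 | 4-acetyl-2-methoxy-6-(prop-2-enyl)phenyl acetate | CC(=O)Oc1c(CC=C)cc(C(C)=O)cc1OC
F6 | step 3 | 4-acetyl-2-methoxy-6-(2-oxoethyl)phenyl acetate | CC(=O)Oc1c(CC=O)cc(C(C)=O)cc1OC
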